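Everything rests on cutting the C2–C3 bond of ring C. C2, the only stereocentre, is benzylic to ring B and bonded to O1; once C2–C3 is cut it is simply the CH2 of a ring B benzyl ether on the ring A phenol, carrying two enantiotopic, hydridic hydrogens. With a terminal diazoketone on ring A ortho to this ether, Rh2(PTTL)4 generates a carbenoid at the future C3 that inserts into one of these C–H bonds, closing ring C and fixing C2 in one neutral operation. The precursor is therefore an ortho-(benzyloxy)aryl diazomethyl ketone carrying all four methoxy groups, with the ring B phenol masked as a triisopropylsilyl ether.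

Key step: step 6

Assumption: C2 of the target is (S) (CIP order O1 > C1' of ring B > C3 > H), and the Rh2(PTTL)4 enantiomer that induces this configuration is assigned by a first run.

Step 1
Reactants: 1 3-hydroxy-4,5-dimethoxybenzaldehyde; 2 triisopropylsilyl chloride
Product: 3 3,4-dimethoxy-5-[(triisopropylsilyl)oxy]benzaldehyde
Conditions: imidazole, DMF, 0 °C to rt
Reagents that add atoms: triisopropylsilyl chloride (this is compound 2), CC(C)[Si](Cl)(C(C)C)C(C)C
Why: Imidazole-promoted O-silylation of a phenol is routine, and the bulky triisopropylsilyl ether is chosen because it should outlast NaBH4, K2CO3 and LiN(SiMe3)2 and still be removable with fluoride under non-basic conditions at the end.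

Step 2
Reactants: 3 3,4-dimethoxy-5-[(triisopropylsilyl)oxy]benzaldehyde
Product: 4 {3,4-dimethoxy-5-[(triisopropylsilyl)oxy]phenyl}methanol
Conditions: NaBH4, THF/MeOH, 0 °C; sat. NH4Cl
Reagents that add atoms: none
Why: Borohydride reduction of an aromatic aldehyde to the benzylic alcohol is fast at 0 °C, and the hindered aryl silyl ether should survive the short exposure.

Step 3
Reactants: 4 {3,4-dimethoxy-5-[(triisopropylsilyl)oxy]phenyl}methanol
Product: 5 3,4-dimethoxy-5-[(triisopropylsilyl)oxy]benzyl bromide
Conditions: CBr4, PPh3, CH2Cl2, 0 °C; short silica plug, used at once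
Reagents that add atoms: tetrabromomethane, BrC(Br)(Br)Br
Why: In the Appel reaction the alcohol is activated as an alkoxyphosphonium ion and displaced by bromide under near-neutral conditions, which spares the silyl ether and releases no HBr onto the electron-rich ring.

Step 4
Reactants: 5 3,4-dimethoxy-5-[(triisopropylsilyl)oxy]benzyl bromide; 6 2'-hydroxy-3',4'-dimethoxyacetophenone
Product: 7 1-[3,4-dimethoxy-2-({3,4-dimethoxy-5-[(triisopropylsilyl)oxy]benzyl}oxy)phenyl]ethan-1-one
Conditions: K2CO3 (dry), DMF, rt to 40 °C
Reagents that add atoms: none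
Why: In this Williamson ether synthesis the chelated phenol of 6 is deprotonated by carbonate and the phenoxide displaces the reactive primary benzylic bromide by SN2, a standard O-alkylation of 2'-hydroxyacetophenones in which the methyl ketone is not enolised.

Step 5
Reactants: 7 1-[3,4-dimethoxy-2-({3,4-dimethoxy-5-[(triisopropylsilyl)oxy]benzyl}oxy)phenyl]ethan-1-one
Product: 9 2-diazo-1-[3,4-dimethoxy-2-({3,4-dimethoxy-5-[(triisopropylsilyl)oxy]benzyl}oxy)phenyl]ethan-1-one, via trifluoroacetyl diketone 8 (not isolated)
Conditions: LiN(SiMe3)2, THF, −78 °C; CF3CO2CH2CF3, −78 °C; cold 1 M HCl quench, crude 8; then MsN3, Et3N, H2O, MeCN, rt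
Reagents that add atoms: 2,2,2-trifluoroethyl trifluoroacetate, O=C(OCC(F)(F)F)C(F)(F)F (CF3CO group, present in 8 only); methanesulfonyl azide, CS(=O)(=O)N=[N+]=[N-] (the two diazo nitrogens of 9)
Why: In this detrifluoroacetylative diazo transfer (a Regitz-type transfer to an activated methyl ketone) the kinetic lithium enolate is C-acylated by the trifluoroethyl ester, the acidic 1,3-diketone 8 adds to the sulfonyl azide under triethylamine, and the adduct fragments with loss of the trifluoroacetyl group to leave the terminal diazoketone, while the amide base at −78 °C should touch neither the benzylic ether nor the silyl ether.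

Step 6
Reactants: 9 2-diazo-1-[3,4-dimethoxy-2-({3,4-dimethoxy-5-[(triisopropylsilyl)oxy]benzyl}oxy)phenyl]ethan-1-one
Product: 10 (2S)-2-{3,4-dimethoxy-5-[(triisopropylsilyl)oxy]phenyl}-7,8-dimethoxychroman-4-one
Conditions: Rh2(PTTL)4 (2 mol %, the one enantiomer that gives 10), 4 Å MS, toluene, −20 to 0 °C, slow addition of 9
Reagents that add atoms: none
Why: Rh2(PTTL)4 (dirhodium tetrakis[N-phthaloyl-tert-leucinate], a carboxylate of divalent rhodium) strips N2 from 9 to give an electrophilic rhodium carbenoid at C3, which engages one of the two O1–CH2 hydrogens in a concerted, asynchronous three-centre transition state with hydride-like character, so that C2–C3 forms as the metal leaves. The reaction type is the established intramolecular carbenoid C–H insertion of ortho-alkoxyaryl diazoketones, which delivers chroman-4-ones under chiral dirhodium carboxylate catalysis. Ring C closes by a 1,6-insertion: C3, C4, C4a, C8a, O1 and C2 make up the forming six-membered ring, with the ring B aryl group pseudo-equatorial. The single new stereocentre C2 is controlled by the catalyst, whose phthalimido-walled chiral pocket should present the carbenoid to only one of the two enantiotopic benzylic hydrogens; the conditions are neutral and cold, so C2 should not be epimerised by ring opening afterwards. The selectivity required is C–H insertion over attack of the carbenoid on O1 (five-membered oxonium ylide, then 1,2-benzyl shift to a benzofuran-3-one) and over carbene dimerisation; the substrate favours insertion because the C2–H bonds are the most hydridic in the molecule (flanked by the O1 lone pair and the electron-rich ring B) and O1 is an aryl ether oxygen, less nucleophilic than a dialkyl ether, and toluene as a non-polar solvent with slow addition of 9 supports this.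

Step 7
Reactants: 10 (2S)-2-{3,4-dimethoxy-5-[(triisopropylsilyl)oxy]phenyl}-7,8-dimethoxychroman-4-one
Product: 11 (2S)-2-(3-hydroxy-4,5-dimethoxyphenyl)-7,8-dimethoxychroman-4-one
Conditions: HF·pyridine, pyridine, THF, 0 °C to rt; pH 7 buffer
Reagents that add atoms: none
Why: Fluoride-induced desilylation of the aryl silyl ether is driven by the Si–F bond, and the pyridine-buffered, weakly acidic medium avoids the base-induced retro-oxa-Michael opening of ring C to the 2'-hydroxychalcone that would racemise C2.

Compound list
1 | 3-hydroxy-4,5-dimethoxybenzaldehyde | COc1cc(C=O)cc(O)c1OC | starting material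
2 | triisopropylsilyl chloride | CC(C)[Si](Cl)(C(C)C)C(C)C | starting material
3 | 3,4-dimethoxy-5-[(triisopropylsilyl)oxy]benzaldehyde | COc1cc(C=O)cc(O[Si](C(C)C)(C(C)C)C(C)C)c1OC | intermediate
4 | {3,4-dimethoxy-5-[(triisopropylsilyl)oxy]phenyl}methanol | COc1cc(CO)cc(O[Si](C(C)C)(C(C)C)C(C)C)c1OC | intermediate
5 | 3,4-dimethoxy-5-[(triisopropylsilyl)oxy]benzyl bromide | COc1cc(CBr)cc(O[Si](C(C)C)(C(C)C)C(C)C)c1OC | intermediate
6 | 2'-hydroxy-3',4'-dimethoxyacetophenone | CC(=O)c1ccc(OC)c(OC)c1O | starting material
7 | 1-[3,4-dimethoxy-2-({3,4-dimethoxy-5-[(triisopropylsilyl)oxy]benzyl}oxy)phenyl]ethan-1-one | CC(=O)c1ccc(OC)c(OC)c1OCc1cc(OC)c(OC)c(O[Si](C(C)C)(C(C)C)C(C)C)c1 | intermediate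
8 | 4,4,4-trifluoro-1-[3,4-dimethoxy-2-({3,4-dimethoxy-5-[(triisopropylsilyl)oxy]benzyl}oxy)phenyl]butane-1,3-dione | O=C(CC(=O)C(F)(F)F)c1ccc(OC)c(OC)c1OCc1cc(OC)c(OC)c(O[Si](C(C)C)(C(C)C)C(C)C)c1 | intermediate
9 | 2-diazo-1-[3,4-dimethoxy-2-({3,4-dimethoxy-5-[(triisopropylsilyl)oxy]benzyl}oxy)phenyl]ethan-1-one | [N-]=[N+]=CC(=O)c1ccc(OC)c(OC)c1OCc1cc(OC)c(OC)c(O[Si](C(C)C)(C(C)C)C(C)C)c1 | intermediate
10 | (2S)-2-{3,4-dimethoxy-5-[(triisopropylsilyl)oxy]phenyl}-7,8-dimethoxychroman-4-one | COc1cc([C@@H]2CC(=O)c3ccc(OC)c(OC)c3O2)cc(O[Si](C(C)C)(C(C)C)C(C)C)c1OC | intermediate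
11 | (2S)-2-(3-hydroxy-4,5-dimethoxyphenyl)-7,8-dimethoxychroman-4-one | COc1cc([C@@H]2CC(=O)c3ccc(OC)c(OC)c3O2)cc(O)c1OC | target

Total step count: 7.
Longest linear sequence: 7 steps (1 → 3 → 4 → 5 → 7 → 9 → 10 → 11; acetophenone 6 enters at step 4).

Steps most likely to fail

1. Step 6. The carbenoid may be intercepted by the lone pair of O1, followed by 1,2-migration of the benzyl group and contraction to a five-membered ring. The carbene may also dimerise, or the catalyst may discriminate poorly between the two benzylic hydrogens, which would erode the enantiomeric purity. Fallback, setting out from 6 and 1 and coming back at 11: Claisen–Schmidt condensation of 6 with unprotected 1 (KOH, EtOH/H2O, rt; the phenoxide of 1 is meta to the formyl group and does not switch it off) should give (E)-1-(2-hydroxy-3,4-dimethoxyphenyl)-3-(3-hydroxy-4,5-dimethoxyphenyl)prop-2-en-1-one F1. Intramolecular oxa-Michael addition (NaOAc, EtOH, reflux) should then close ring C to racemic 2-(3-hydroxy-4,5-dimethoxyphenyl)-7,8-dimethoxychroman-4-one F2. Kinetic resolution by asymmetric transfer hydrogenation (RuCl[(R,R)-TsDPEN](p-cymene), HCO2H/Et3N, EtOAc, rt, stopped just past half conversion) should reduce the (R)-ketone to (2R,4R)-2-(3-hydroxy-4,5-dimethoxyphenyl)-7,8-dimethoxychroman-4-ol F3, which is removed by chromatography, and leave the (S)-flavanone 11. The catalyst antipode is assigned from the usual model and would be confirmed on a small scale; at most half of F2 can be used.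

2. Step 5. C-acylation of the enolate may be incomplete, or the aryl silyl ether may be lost under the basic diazo-transfer and work-up conditions. Fallback, setting out from 7 and coming back at 9: the kinetic enolate of 7 (LiN(SiMe3)2, THF, −78 °C) is trapped with TMSCl to give {[1-(3,4-dimethoxy-2-{[3,4-dimethoxy-5-(triisopropylsilyloxy)benzyl]oxy}phenyl)ethenyl]oxy}trimethylsilane F4, used crude. NBS (THF, 0 °C), which should react first with the silyl enol ether as the most nucleophilic site, converts it into 2-bromo-1-[3,4-dimethoxy-2-({3,4-dimethoxy-5-[(triisopropylsilyl)oxy]benzyl}oxy)phenyl]ethan-1-one F5. N,N'-Ditosylhydrazine with DBU (THF, 0 °C) should then give diazoketone 9 by N-alkylation and loss of two sulfinate groups.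

3. Step 4. Alkylation of the hydrogen-bonded, doubly ortho-flanked phenoxide may be sluggish, leaving time for silyl transfer from the aryl silyl ether to phenoxide or for decomposition of the benzylic bromide. Fallback, setting out from 4 and 6 and coming back at 7: Mitsunobu etherification (PPh3, DIAD, THF, 0 °C to rt) couples alcohol 4 directly with phenol 6, a dehydrative coupling that needs neither the bromide 5 nor a carbonate base; no compound outside the list is made (entry F0).

Further compounds
F1 | step 6 | (E)-1-(2-hydroxy-3,4-dimethoxyphenyl)-3-(3-hydroxy-4,5-dimethoxyphenyl)prop-2-en-1-one | COc1ccc(C(=O)/C=C/c2cc(O)c(OC)c(OC)c2)c(O)c1OC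
F2 | step 6 | racemic 2-(3-hydroxy-4,5-dimethoxyphenyl)-7,8-dimethoxychroman-4-one | COc1cc(C2CC(=O)c3ccc(OC)c(OC)c3O2)cc(O)c1OC
F3 | step 6 | (2R,4R)-2-(3-hydroxy-4,5-dimethoxyphenyl)-7,8-dimethoxychroman-4-ol | COc1cc([C@H]2C[C@@H](O)c3ccc(OC)c(OC)c3O2)cc(O)c1OC
F4 | step 5 | {[1-(3,4-dimethoxy-2-{[3,4-dimethoxy-5-(triisopropylsilyloxy)benzyl]oxy}phenyl)ethenyl]oxy}trimethylsilane | C=C(O[Si](C)(C)C)c1ccc(OC)c(OC)c1OCc1cc(OC)c(OC)c(O[Si](C(C)C)(C(C)C)C(C)C)c1
F5 | step 5 | 2-bromo-1-[3,4-dimethoxy-2-({3,4-dimethoxy-5-[(triisopropylsilyl)oxy]benzyl}oxy)phenyl]ethan-1-one | BrCC(=O)c1ccc(OC)c(OC)c1OCc1cc(OC)c(OC)c(O[Si](C(C)C)(C(C)C)C(C)C)c1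
F0 | step 4 | none | none
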